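The polyene is cut at the C12–C13 single bond (carotenoid numbering), the centre of the (E,E)-2-methyl-1,3-diene C11=C12–C13(C20H3)=C14 that links the acetylenic 3-hydroxy-β ring (C1–C6, C7≡C8) to the 3-hydroxy-ε ring (C1'–C6'). The key step is a one-flask, three-component Negishi sequence. The terminal alkyne C11≡C12 of a β-ring enediyne is hydrozirconated. The alkenylmetal then displaces, trans-selectively, one bromine at the gem-dibromide carbon C13 of an ε-ring hexaenyl 1,1-dibromide, and the second bromine is exchanged for the C20 methyl with retention. One operation thus forms C12–C13, fixes both flanking E double bonds and installs the methyl branch.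

Key step: step 15

Assumption: (R)-α-ionone (1) and (4R,6R)-actinol (16) are taken as purchasable in enantiopure form; positions are named by carotenoid numbering (unprimed for the β half, primed for the ε half), TBS = tert-butyldimethylsilyl, and all polyenes are handled under argon in dim light.

Step 1
Reactants: 1 (R)-α-ionone; 2 diethyl (cyanomethyl)phosphonate
Product: 3 (2E,4E)-3-methyl-5-[(1R)-2,6,6-trimethylcyclohex-2-en-1-yl]penta-2,4-dienenitrile
Conditions: NaH, THF, 0 °C to rt; minor 9'Z isomer removed by chromatography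
Reagents that add atoms: none
Why: Horner–Wadsworth–Emmons olefination of the methyl ketone by a stabilised phosphonate carbanion that is too weakly basic to enolise C6' (no stereocentre is formed or touched) and that places the nitrile preferentially trans to the dienyl chain.

Step 2
Reactants: 3 C15 nitrile
Product: 4 (2E,4E)-3-methyl-5-[(1R)-2,6,6-trimethyl-4-oxocyclohex-2-en-1-yl]penta-2,4-dienenitrile
Conditions: t-BuOOH (70% aq), Rh2(cap)4 (cap = caprolactamate, cat.), K2CO3, CH2Cl2, rt
Reagents that add atoms: tert-butyl hydroperoxide, CC(C)(C)OO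
Why: Radical allylic C–H oxidation (tert-butylperoxyl chain mediated by the dirhodium carboxamidate) attacks the only secondary allylic CH2 of the ring, C3', and carries it to the conjugated enone, whereas the tertiary C6'–H is shielded by the gem-dimethyl group and the C5' methyl, so the C6' stereocentre should stay intact.

Step 3
Reactants: 4 3'-oxo nitrile
Product: 5 (2E,4E)-5-[(1R,4R)-4-hydroxy-2,6,6-trimethylcyclohex-2-en-1-yl]-3-methylpenta-2,4-dienenitrile
Conditions: K[sec-Bu3BH], THF, −78 °C; then H2O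
Reagents that add atoms: none
Why: 1,2-Reduction of the β,β-disubstituted cyclohexenone by a bulky trialkylborohydride; with the C6' chain pseudoaxial (avoiding A(1,2) strain with the C5' methyl) the C1' methyl anti to it is axial and shields that face, so hydride should arrive on the chain side and set the 3'R (3',6'-trans) carbinol.

Step 4
Reactants: 5 hydroxy nitrile
Product: 6 (2E,4E)-5-[(1R,4R)-4-(TBS-oxy)-2,6,6-trimethylcyclohex-2-en-1-yl]-3-methylpenta-2,4-dienenitrile
Conditions: TBSCl, imidazole, DMF, rt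
Reagents that add atoms: tert-butyldimethylsilyl chloride, CC(C)(C)[Si](C)(C)Cl
Why: Imidazole-promoted silylation of the secondary allylic alcohol protects the hydroxyl against the hydride, carbanion, zirconium and zinc reagents used later.

Step 5
Reactants: 6 silyl ether nitrile
Product: 8 (2E,4E)-5-[(1R,4R)-4-(TBS-oxy)-2,6,6-trimethylcyclohex-2-en-1-yl]-3-methylpenta-2,4-dienal, via N-diisobutylaluminio imine 7 (not isolated)
Conditions: i-Bu2AlH, CH2Cl2, −78 °C; then wet SiO2 / H2O
Reagents that add atoms: water, O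
Why: Partial reduction of the nitrile by one equivalent of i-Bu2AlH stops at the N-aluminio imine, which is hydrolysed on work-up to the enal without touching the silyl ether or the double bonds.

Step 6
Reactants: 8 C15 aldehyde; 9 diethyl (3-cyano-2-methylprop-2-en-1-yl)phosphonate
Product: 10 (2E,4E,6E,8E)-9-[(1R,4R)-4-(TBS-oxy)-2,6,6-trimethylcyclohex-2-en-1-yl]-3,7-dimethylnona-2,4,6,8-tetraenenitrile
Conditions: NaH, THF, 0 °C to rt; minor 13'Z isomer removed by chromatography
Reagents that add atoms: none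
Why: Horner–Wadsworth–Emmons olefination of the enal with the vinylogous phosphonate anion, which reacts at the phosphorus-bearing carbon to form C11'=C12' as the E alkene and should give C13'=C14' predominantly E.

Step 7
Reactants: 10 C20 nitrile
Product: 12 (2E,4E,6E,8E)-9-[(1R,4R)-4-(TBS-oxy)-2,6,6-trimethylcyclohex-2-en-1-yl]-3,7-dimethylnona-2,4,6,8-tetraenal, via N-diisobutylaluminio imine 11 (not isolated)
Conditions: i-Bu2AlH, CH2Cl2, −78 °C; then wet SiO2 / H2O
Reagents that add atoms: water, O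
Why: The same partial nitrile reduction to an N-aluminio imine and hydrolysis delivers the polyenal directly at the aldehyde oxidation level.

Step 8
Reactants: 12 C20 aldehyde; 13 (triphenylphosphoranylidene)acetaldehyde
Product: 14 (2E,4E,6E,8E,10E)-11-[(1R,4R)-4-(TBS-oxy)-2,6,6-trimethylcyclohex-2-en-1-yl]-5,9-dimethylundeca-2,4,6,8,10-pentaenal
Conditions: toluene, 80 °C
Reagents that add atoms: none
Why: Wittig olefination with the stabilised formyl ylide gives the E alkene at C15'=C15 and extends the chain by two carbons to the aldehyde carbon C14.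

Step 9
Reactants: 14 C22 aldehyde
Product: 15 tert-butyl{[(1R,4R)-4-[(1E,3E,5E,7E,9E)-12,12-dibromo-3,7-dimethyldodeca-1,3,5,7,9,11-hexaen-1-yl]-3,5,5-trimethylcyclohex-2-en-1-yl]oxy}dimethylsilane
Conditions: CBr4, PPh3, Zn dust, CH2Cl2, rt (ylide pre-formed); then 14, 0 °C to rt
Reagents that add atoms: carbon tetrabromide, BrC(Br)(Br)Br
Why: Ramirez–Corey–Fuchs dibromo-olefination with Ph3P=CBr2 turns the aldehyde carbon C14 into the C14=C13Br2 terminus, and the zinc-dust variant keeps the medium neutral for the silyl ether and the polyene.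

Step 10
Reactants: 16 (4R,6R)-actinol
Product: 17 (4R,6R)-4-(TBS-oxy)-2,2,6-trimethylcyclohexan-1-one
Conditions: TBSCl, imidazole, DMF, rt
Reagents that add atoms: tert-butyldimethylsilyl chloride, CC(C)(C)[Si](C)(C)Cl
Why: Standard silylation of the secondary alcohol, whose configuration (the future 3R centre) comes from the chiral pool.

Step 11
Reactants: 17 silyloxy ketone
Product: 19 (4R)-4-(TBS-oxy)-2,6,6-trimethylcyclohex-1-en-1-yl trifluoromethanesulfonate, via lithium enolate 18 (not isolated)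
Conditions: LiN(i-Pr)2, THF, −78 °C; then PhNTf2, −78 °C to rt
Reagents that add atoms: N-phenylbis(trifluoromethanesulfonimide), O=S(=O)(N(c1ccccc1)S(=O)(=O)C(F)(F)F)C(F)(F)F
Why: Enolisation is possible only toward the methyl-bearing α-carbon (the other α-carbon is quaternary), and O-triflation of the lithium enolate gives the tetrasubstituted enol triflate, erasing the methyl-bearing stereocentre by design and leaving the silyloxy carbon untouched.

Step 12
Reactants: 19 enol triflate; 20 (2E)-3-methylpent-2-en-4-yn-1-ol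
Product: 21 (2E)-5-[(4R)-4-(TBS-oxy)-2,6,6-trimethylcyclohex-1-en-1-yl]-3-methylpent-2-en-4-yn-1-ol
Conditions: Pd(PPh3)4 (cat.), CuI (cat.), Et3N, DMF, rt
Reagents that add atoms: none
Why: Sonogashira coupling of the enol triflate with the terminal alkyne forms the C6–C7 bond under mild amine base, keeps the E geometry of the enyne and tolerates the free primary alcohol.

Step 13
Reactants: 21 enynol
Product: 22 (2E)-5-[(4R)-4-(TBS-oxy)-2,6,6-trimethylcyclohex-1-en-1-yl]-3-methylpent-2-en-4-ynal
Conditions: MnO2, CH2Cl2, rt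
Reagents that add atoms: none
Why: Chemoselective MnO2 oxidation of the allylic alcohol stops at the enal and leaves the alkyne and the silyl ether alone.

Step 14
Reactants: 22 enynal
Product: 23 tert-butyldimethyl{[(1R)-3,5,5-trimethyl-4-[(3E)-3-methylhex-3-ene-1,5-diyn-1-yl]cyclohex-3-en-1-yl]oxy}silane
Conditions: Me3SiCHN2, LiN(i-Pr)2, THF, −78 °C; then 22, −78 °C to rt
Reagents that add atoms: (trimethylsilyl)diazomethane, C[Si](C)(C)C=[N+]=[N-]
Why: Colvin rearrangement: lithio(trimethylsilyl)diazomethane adds to the aldehyde, Peterson-type elimination and loss of N2 give an alkylidene carbene, and 1,2-hydrogen shift delivers the terminal alkyne C11≡C12 in an aprotic medium that cannot add an alcohol to the enyne.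

Step 15
Reactants: 23 terminal enediyne; 15 hexaenyl 1,1-dibromide
Product: 27 bis(tert-butyldimethylsilyl) ether of the target, via alkenylzirconocene chloride 24 (not isolated), via alkenylzinc bromide 25 (not isolated), via 13-bromo polyene 26 (not isolated)
Conditions: 23, Cp2Zr(H)Cl, THF, rt, dark; then ZnBr2, 15, PdCl2(DPEphos) (cat.), 0 °C to rt; then Me2Zn, Pd(P(t-Bu)3)2 (cat.), rt
Reagents that add atoms: dimethylzinc, C[Zn]C
Why: Syn-hydrozirconation of the terminal C11≡C12 alkyne of 23 puts zirconium on C12 and fixes C11=C12 as E, and ZnBr2 transmetalates 24 to the more reactive alkenylzinc 25. Zerovalent palladium carrying DPEphos inserts into the C13–Br bond of 15 that is trans to the C15 chain (the less hindered one, cis to H14), and transmetalation with 25 followed by reductive elimination forges the C12–C13 bond to give bromodiene 26. Added Pd(P(t-Bu)3)2 then activates the remaining hindered C13–Br bond at room temperature and Me2Zn delivers the C20 methyl with retention, because transmetalation and reductive elimination at the monoligated palladium should outrun π–σ–π isomerisation of the dienylpalladium. The closest known reaction type is the hydrozirconation–Negishi coupling combined with the trans-selective monoalkenylation and subsequent methylation of 1,1-dibromoalkenes to (1E)-2-methyl-1,3-dienes. No ring is closed and no stereocentre is created; the two new stereo-elements are the E geometries at C11=C12 and C13=C14, controlled by the syn addition of Zr–H and by the steric differentiation of the two bromines of 15. The step needs hydrozirconation of the terminal alkyne only, monoalkenylation only and no geometric scrambling: the C7≡C8 alkyne is shielded by fully substituted C6 and C9, the DPEphos catalyst should insert only sluggishly into the internal C–Br bond of 26 at room temperature, and the silyl ethers keep both hydroxyls inert to the zirconium and zinc reagents.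

Step 16
Reactants: 27 bis-silyl ether
Product: 28 (3R,3'R,6'R)-7,8-didehydro-β,ε-carotene-3,3'-diol (target)
Conditions: Bu4NF, THF, 0 °C to rt, dark
Reagents that add atoms: none
Why: Fluoride-driven desilylation (Si–F bond formation) frees both hydroxyls under non-acidic conditions that avoid ionisation of the allylic C3' carbinol and spare the polyene and the enyne.

Compound list
1 | (R)-α-ionone, (3E)-4-[(1R)-2,6,6-trimethylcyclohex-2-en-1-yl]but-3-en-2-one | CC1=CCCC(C)(C)[C@H]1/C=C/C(C)=O | starting material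
2 | diethyl (cyanomethyl)phosphonate | CCOP(=O)(CC#N)OCC | starting material
3 | (2E,4E)-3-methyl-5-[(1R)-2,6,6-trimethylcyclohex-2-en-1-yl]penta-2,4-dienenitrile | CC1=CCCC(C)(C)[C@H]1/C=C/C(C)=C/C#N | intermediate
4 | (2E,4E)-3-methyl-5-[(1R)-2,6,6-trimethyl-4-oxocyclohex-2-en-1-yl]penta-2,4-dienenitrile | CC1=CC(=O)CC(C)(C)[C@H]1/C=C/C(C)=C/C#N | intermediate
5 | (2E,4E)-5-[(1R,4R)-4-hydroxy-2,6,6-trimethylcyclohex-2-en-1-yl]-3-methylpenta-2,4-dienenitrile | CC1=C[C@H](O)CC(C)(C)[C@H]1/C=C/C(C)=C/C#N | intermediate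
6 | TBS ether of 5 | CC1=C[C@H](O[Si](C)(C)C(C)(C)C)CC(C)(C)[C@H]1/C=C/C(C)=C/C#N | intermediate
7 | N-(diisobutylaluminio) imine of aldehyde 8 | CC1=C[C@H](O[Si](C)(C)C(C)(C)C)CC(C)(C)[C@H]1/C=C/C(C)=C/C=N[Al](CC(C)C)CC(C)C | intermediate (not isolated)
8 | (2E,4E)-5-[(1R,4R)-4-(TBS-oxy)-2,6,6-trimethylcyclohex-2-en-1-yl]-3-methylpenta-2,4-dienal | CC1=C[C@H](O[Si](C)(C)C(C)(C)C)CC(C)(C)[C@H]1/C=C/C(C)=C/C=O | intermediate
9 | diethyl (3-cyano-2-methylprop-2-en-1-yl)phosphonate (E/Z mixture as sold) | CCOP(=O)(CC(C)=CC#N)OCC | starting material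
10 | (2E,4E,6E,8E)-9-[(1R,4R)-4-(TBS-oxy)-2,6,6-trimethylcyclohex-2-en-1-yl]-3,7-dimethylnona-2,4,6,8-tetraenenitrile | CC1=C[C@H](O[Si](C)(C)C(C)(C)C)CC(C)(C)[C@H]1/C=C/C(C)=C/C=C/C(C)=C/C#N | intermediate
11 | N-(diisobutylaluminio) imine of aldehyde 12 | CC1=C[C@H](O[Si](C)(C)C(C)(C)C)CC(C)(C)[C@H]1/C=C/C(C)=C/C=C/C(C)=C/C=N[Al](CC(C)C)CC(C)C | intermediate (not isolated)
12 | (2E,4E,6E,8E)-9-[(1R,4R)-4-(TBS-oxy)-2,6,6-trimethylcyclohex-2-en-1-yl]-3,7-dimethylnona-2,4,6,8-tetraenal | CC1=C[C@H](O[Si](C)(C)C(C)(C)C)CC(C)(C)[C@H]1/C=C/C(C)=C/C=C/C(C)=C/C=O | intermediate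
13 | (triphenylphosphoranylidene)acetaldehyde | O=CC=P(c1ccccc1)(c1ccccc1)c1ccccc1 | starting material
14 | (2E,4E,6E,8E,10E)-11-[(1R,4R)-4-(TBS-oxy)-2,6,6-trimethylcyclohex-2-en-1-yl]-5,9-dimethylundeca-2,4,6,8,10-pentaenal | CC1=C[C@H](O[Si](C)(C)C(C)(C)C)CC(C)(C)[C@H]1/C=C/C(C)=C/C=C/C(C)=C/C=C/C=O | intermediate
15 | tert-butyl{[(1R,4R)-4-[(1E,3E,5E,7E,9E)-12,12-dibromo-3,7-dimethyldodeca-1,3,5,7,9,11-hexaen-1-yl]-3,5,5-trimethylcyclohex-2-en-1-yl]oxy}dimethylsilane | CC1=C[C@H](O[Si](C)(C)C(C)(C)C)CC(C)(C)[C@H]1/C=C/C(C)=C/C=C/C(C)=C/C=C/C=C(Br)Br | intermediate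
16 | (4R,6R)-4-hydroxy-2,2,6-trimethylcyclohexan-1-one (actinol) | O=C1C(C)(C)C[C@H](O)C[C@H]1C | starting material
17 | (4R,6R)-4-(TBS-oxy)-2,2,6-trimethylcyclohexan-1-one | O=C1C(C)(C)C[C@H](O[Si](C)(C)C(C)(C)C)C[C@H]1C | intermediate
18 | lithium (4R)-4-(TBS-oxy)-2,6,6-trimethylcyclohex-1-en-1-olate | CC1=C(O[Li])C(C)(C)C[C@H](O[Si](C)(C)C(C)(C)C)C1 | intermediate (not isolated)
19 | (4R)-4-(TBS-oxy)-2,6,6-trimethylcyclohex-1-en-1-yl trifluoromethanesulfonate | CC1=C(OS(=O)(=O)C(F)(F)F)C(C)(C)C[C@H](O[Si](C)(C)C(C)(C)C)C1 | intermediate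
20 | (2E)-3-methylpent-2-en-4-yn-1-ol | C#C/C(C)=C/CO | starting material
21 | (2E)-5-[(4R)-4-(TBS-oxy)-2,6,6-trimethylcyclohex-1-en-1-yl]-3-methylpent-2-en-4-yn-1-ol | OC/C=C(\C)C#CC1=C(C)C[C@@H](O[Si](C)(C)C(C)(C)C)CC1(C)C | intermediate
22 | (2E)-5-[(4R)-4-(TBS-oxy)-2,6,6-trimethylcyclohex-1-en-1-yl]-3-methylpent-2-en-4-ynal | O=C/C=C(\C)C#CC1=C(C)C[C@@H](O[Si](C)(C)C(C)(C)C)CC1(C)C | intermediate
23 | tert-butyldimethyl{[(1R)-3,5,5-trimethyl-4-[(3E)-3-methylhex-3-ene-1,5-diyn-1-yl]cyclohex-3-en-1-yl]oxy}silane | C#C/C=C(\C)C#CC1=C(C)C[C@@H](O[Si](C)(C)C(C)(C)C)CC1(C)C | intermediate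
24 | chlorobis(cyclopentadienyl)[(1E,3E)-dienynyl]zirconium from 23 (zirconium on C12; cyclopentadienyl rings drawn σ-bonded) | Cl[Zr](/C=C/C=C(\C)C#CC1=C(C)C[C@@H](O[Si](C)(C)C(C)(C)C)CC1(C)C)(C2C=CC=C2)C2C=CC=C2 | intermediate (not isolated)
25 | (1E,3E)-dienynylzinc bromide from 24 (zinc on C12) | Br[Zn]/C=C/C=C(\C)C#CC1=C(C)C[C@@H](O[Si](C)(C)C(C)(C)C)CC1(C)C | intermediate (not isolated)
26 | 13-bromo polyene: bis-TBS ether of the target with bromine in place of the C13 methyl (C15 and C12 trans across C13=C14) | CC1=C[C@H](O[Si](C)(C)C(C)(C)C)CC(C)(C)[C@H]1/C=C/C(C)=C/C=C/C(C)=C/C=C/C=C(Br)/C=C/C=C(\C)C#CC1=C(C)C[C@@H](O[Si](C)(C)C(C)(C)C)CC1(C)C | intermediate (not isolated)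
27 | (3R,3'R,6'R)-3,3'-bis(TBS-oxy)-7,8-didehydro-β,ε-carotene | CC1=C[C@H](O[Si](C)(C)C(C)(C)C)CC(C)(C)[C@H]1/C=C/C(C)=C/C=C/C(C)=C/C=C/C=C(C)/C=C/C=C(\C)C#CC1=C(C)C[C@@H](O[Si](C)(C)C(C)(C)C)CC1(C)C | intermediate
28 | (3R,3'R,6'R)-7,8-didehydro-β,ε-carotene-3,3'-diol | CC1=C[C@H](O)CC(C)(C)[C@H]1/C=C/C(C)=C/C=C/C(C)=C/C=C/C=C(C)/C=C/C=C(\C)C#CC1=C(C)C[C@@H](O)CC1(C)C | target

Total step count: 16. Longest linear sequence: 11 steps (steps 1–9, 15 and 16); the β-ring branch (steps 10–14) joins at step 15.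

Steps most likely to fail

Step 15. The alkenylzirconium or alkenylzinc species may be lost to protonolysis or homocoupling before it cross-couples, a second alkenylation may compete, and the C13=C14 geometry may scramble during methylation while two palladium catalysts share the flask. The fallback sets out from 23 and 15 and separates the events. Cp2Zr(H)Cl-catalysed hydroboration of 23 with pinacolborane (CH2Cl2, rt) gives the isolable (E)-dienynyl pinacol boronate F1. Suzuki coupling of F1 with 15 (Pd(PPh3)4, TlOEt, THF/H2O, rt), which likewise engages the bromine trans to the chain, gives 26, now isolated and freed from the first catalyst. Methylation of purified 26 with Me2Zn and Pd(P(t-Bu)3)2 alone (THF, rt) rejoins the route at 27.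

Step 3. Hydride delivery may show poor facial selectivity, or arrive mainly on the face anti to the chain if the ring conformation differs from the one assumed, and conjugate reduction may compete. The fallback sets out from 4. Luche reduction (NaBH4, CeCl3, MeOH, −78 °C) and separation provide the 3',6'-cis alcohol (2E,4E)-5-[(1R,4S)-4-hydroxy-2,6,6-trimethylcyclohex-2-en-1-yl]-3-methylpenta-2,4-dienenitrile F2. Mitsunobu inversion (4-nitrobenzoic acid, PPh3, DIAD, THF, 0 °C) converts it by SN2 displacement into the 3',6'-trans 4-nitrobenzoate F3. Methanolysis (K2CO3, MeOH, rt) returns to 5, so both epimers are funnelled into the route.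

Step 2. Hydrogen abstraction may be unselective (doubly allylic C6'–H, allylic methyls), peroxyl radicals may add to the dienenitrile, and the C6'–H of the product, acidified by both the ring enone and the nitrile, may epimerise. The fallback sets out from 1 and oxidises before the chain is extended. Ketalisation (1,2-bis(trimethylsilyloxy)ethane, cat. Me3SiOTf, CH2Cl2, −78 °C) gives the dioxolane of (R)-α-ionone F4. Allylic oxidation as in step 2 gives the 3'-oxo ketal F5, and K[sec-Bu3BH] (THF, −78 °C) gives the (3'R,6'R)-hydroxy ketal F6. TBSCl/imidazole gives the silyl ether ketal F7, and PPTS in wet acetone releases (3R,6R)-3-(TBS-oxy)-α-ionone F8. Horner–Wadsworth–Emmons olefination of F8 with 2 (NaH, THF) rejoins the route at 6.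

Further compounds
F1 | step 15 | (E)-dienynyl pinacol boronate from 23 (boron on C12) | CC1(C)OB(/C=C/C=C(\C)C#CC2=C(C)C[C@@H](O[Si](C)(C)C(C)(C)C)CC2(C)C)OC1(C)C
F2 | step 3 | (2E,4E)-5-[(1R,4S)-4-hydroxy-2,6,6-trimethylcyclohex-2-en-1-yl]-3-methylpenta-2,4-dienenitrile | CC1=C[C@@H](O)CC(C)(C)[C@H]1/C=C/C(C)=C/C#N
F3 | step 3 | (1R,4R)-4-[(1E,3E)-4-cyano-3-methylbuta-1,3-dien-1-yl]-3,5,5-trimethylcyclohex-2-en-1-yl 4-nitrobenzoate | CC1=C[C@H](OC(=O)c2ccc(cc2)[N+](=O)[O-])CC(C)(C)[C@H]1/C=C/C(C)=C/C#N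
F4 | step 2 | 2-methyl-2-[(E)-2-[(1R)-2,6,6-trimethylcyclohex-2-en-1-yl]ethenyl]-1,3-dioxolane | CC1=CCCC(C)(C)[C@H]1/C=C/C1(C)OCCO1
F5 | step 2 | (4R)-3,5,5-trimethyl-4-[(E)-2-(2-methyl-1,3-dioxolan-2-yl)ethenyl]cyclohex-2-en-1-one | CC1=CC(=O)CC(C)(C)[C@H]1/C=C/C1(C)OCCO1
F6 | step 2 | (1R,4R)-3,5,5-trimethyl-4-[(E)-2-(2-methyl-1,3-dioxolan-2-yl)ethenyl]cyclohex-2-en-1-ol | CC1=C[C@H](O)CC(C)(C)[C@H]1/C=C/C1(C)OCCO1
F7 | step 2 | TBS ether of F6 | CC1=C[C@H](O[Si](C)(C)C(C)(C)C)CC(C)(C)[C@H]1/C=C/C1(C)OCCO1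
F8 | step 2 | (3E)-4-[(1R,4R)-4-(TBS-oxy)-2,6,6-trimethylcyclohex-2-en-1-yl]but-3-en-2-one | CC1=C[C@H](O[Si](C)(C)C(C)(C)C)CC(C)(C)[C@H]1/C=C/C(C)=O
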